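2.10 µM of enzyme is what the elm flask really works with: call it the free enzyme, F, the enzyme charged less the impurity charged, taken one for one.

common to all: substrate 0.18 M; impurity 3.1 µM
- elm: enzyme 5.2 µM; the very flask that is asked about, followed so far
- cedar: enzyme 2.6 µM; run made earlier
- flask: enzyme 5.2 µM; time 5.0 h

- elm (time / min: target / %): 15.0: 53.7; 25.0: 57.9; 40.0: 60.7; 60.0: 62.8; 120: 66.8; 180: 68.3
- cedar (time / min: target / %): 1.50: 2.0; 3.00: 2.5; 5.00: 2.6; 8.00: 2.0; 12.0: 2.7; 20.0: 2.0

(each reading ± 0.3 percentage points)

- target taken out counts as made
- additions bring no volume worth counting

- Wednesday's: at 5.0 h add enzyme, 50.0% of the amount charged, then wait 1.5 h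
- Monday's: at 5.0 h add substrate, 50.0% of the amount charged, then wait 1.5 h
- Friday's: change nothing and wait 1.5 h more
- Saturday's: at 5.0 h take out 90% of the target then present, then wait 1.5 h

1. target, in percent of the substrate first charged, at 5.0 h
2. the remedy with the largest gain of target, or "none" below 2 percentage points (Wednesday's / Monday's / Friday's / Saturday's / none)
3. target present, with what was taken out counted in, in percent of the substrate first charged, after Wednesday's
4. target present, with what was taken out counted in, in percent of the substrate first charged, after Friday's

Read the cedar run first. Its target lies between 2.0% and 2.7% from the first reading to the last and does not climb, and there the impurity exceeds the enzyme. Elm has twice the enzyme with the same impurity and reads 68.3% at 180 min. Take the killing as fast and finished, then keep the books on the enzyme. In elm the impurity is the limiting reagent of that killing, because it is the smaller charge.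

Enzyme charged: 5.2 µM

Taken by impurity: 3.1 µM

Free, F: 2.10 µM

Impurity left over: 0 µM

Wednesday's dose: 2.60 µM

Free with the dose: 4.70 µM

Now turn the books into target. Let L be the natural log of substrate charged over substrate left, and take L as proportional to the free enzyme. Elm's last reading gives L = 1.15. Wednesday's multiplies F by 2.24, which gives 92.4% target. That is a rough figure, and the dose gets less time than that reading had. The other remedies add no enzyme, and elm gained 1.5 percentage points over its last hour. Choose Wednesday's.

The forecast gives 70.6% at 5.0 h, 87% after Wednesday's and 71.8% after Friday's, and it also picks Wednesday's: “Fresh enzyme meets no remaining impurity, so all 2.6 µM is active and restarts a full burst.” My figure stands above its figure for Wednesday's.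

The flask gives 69.4% at 5.0 h, 88.7% after Wednesday's and 69.6% after Friday's. The best remedy is Wednesday's, gaining 19 points.

    enzyme ⇌ dormant form (K = 2.30, k = 8.13 × 10⁻⁴ /s)
    enzyme + impurity → spent catalyst B (k = 82900 /M/s)
    enzyme → spent catalyst A (k = 0.00147 /s)
    substrate + enzyme → target + enzyme, rate k4*[substrate]*[enzyme]/(1 + ([substrate]/Km4) + ([target]/Kp4)) (0.153 M, 0.0514 M, k = 2630 /M/s)

At its charge the impurity takes enzyme at 0.257 /s, against 0.00147 /s for the enzyme's own death, a ratio of 175. In the flask, spent catalyst B stands at 59.6% by 30.0 min and still at 59.6% at 300 min, while spent catalyst A reaches 40.0%, against F as a share of the charge, 40.4%. The neighbour charged with 1.9 × 10⁻⁶ M of impurity has F = 3.30 µM, a share of 63.5%; its spent catalyst A stands at 62.9% and its target at 82.2%.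

(Readings and results come from a simulation with constants of no real substance; the scatter is artificial.)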